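Retrosynthesis: the benzoate C–O bonds at O5 and O7 are cut first, then C1–C7 (hydroxymethylation of a C1 enol triflate), then C2–C3 of a 3-hydroxycyclohexanone (aldol), which leads back to an open-chain sugar.
Enabling feature: in the cyclohexene (C1 bears C7H2OBz, C2 = vinyl CH, C3–C6 oxygenated) C3 is β to C1, and C4, C5, C6 carry the oxygen pattern of C2, C3, C4 of L-rhamnose; sugar C1 maps on C3, sugar C5 on C1 and the sugar methyl on C2.
Forward: L-rhamnose is opened to a 2,3-acetonide-protected 6-deoxy-hexos-5-ulose; the only ring (the carbocycle) closes by 6-enolexo aldolisation; C7 is then attached and the protecting groups are exchanged for the two benzoates.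
Stereochemistry: C4, C5 and C6 come unchanged from L-rhamnose; C3 is set in the aldol step by the cis-fused dioxolane together with D-proline; the O5 benzoate is placed by axial-selective opening of a C4/C5 orthobenzoate.
Key step: step 7

Assumption: L-rhamnose is used as its commercial monohydrate; carbocyclic compounds carry the target numbering (C1 bears C7), sugar intermediates the sugar numbering.

Step 1
Reactants: 1 L-rhamnose; 2 allyl alcohol
Product: 3 allyl α-L-rhamnopyranoside
Conditions: allyl alcohol (solvent), TfOH (cat.), 80 °C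
Reagents that add atoms: allyl alcohol, C=CCO
Why: Fischer glycosidation under thermodynamic control should favour the α-pyranoside (anomeric effect, axial O2), and the anomeric centre is erased later.

Step 2
Reactants: 3 allyl α-L-rhamnopyranoside; 4 2,2-dimethoxypropane
Product: 5 allyl 2,3-O-isopropylidene-α-L-rhamnopyranoside
Conditions: Me2C(OMe)2, TsOH·H2O (cat.), acetone, rt
Reagents that add atoms: 2,2-dimethoxypropane, COC(C)(C)OC
Why: Acid-catalysed transacetalisation can close a dioxolane only across the cis 2,3-diol of the pyranose chair, which leaves O4 as the single free hydroxyl.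

Step 3
Reactants: 5 allyl 2,3-O-isopropylidene-α-L-rhamnopyranoside; 6 4-methoxybenzyl chloride
Product: 7 allyl 2,3-O-isopropylidene-4-O-(4-methoxybenzyl)-α-L-rhamnopyranoside
Conditions: NaH, Bu4NI (cat.), DMF, 0 °C to rt
Reagents that add atoms: 4-methoxybenzyl chloride, COc1ccc(CCl)cc1
Why: Williamson etherification of the only hydroxyl installs an ether that tolerates base, hydride, oxidation and palladium and is later removed by acid together with the acetonide.

Step 4
Reactants: 7 allyl 2,3-O-isopropylidene-4-O-(4-methoxybenzyl)-α-L-rhamnopyranoside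
Product: 9 2,3-O-isopropylidene-4-O-(4-methoxybenzyl)-L-rhamnopyranose (anomeric mixture), via prop-1-enyl glycoside 8 (not isolated)
Conditions: [Ir(cod)(PMePh2)2]PF6 (cat., H2-activated), THF, rt; then I2, NaHCO3, THF/H2O, 0 °C
Reagents that add atoms: none
Why: Iridium-catalysed allyl-to-propenyl isomerisation followed by iodonium-induced hydrolysis of the enol ether should free the hemiacetal under buffered conditions that spare the acetonide and the 4-methoxybenzyl ether.

Step 5
Reactants: 9 2,3-O-isopropylidene-4-O-(4-methoxybenzyl)-L-rhamnopyranose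
Product: 10 2,3-O-isopropylidene-4-O-(4-methoxybenzyl)-L-rhamnitol (free OH at C1 and C5)
Conditions: NaBH4, MeOH, 0 °C to rt
Reagents that add atoms: none
Why: Borohydride reduction of the open-chain hydroxy aldehyde in equilibrium with the lactol should give the 1,5-diol without touching the stereocentres.

Step 6
Reactants: 10 2,3-O-isopropylidene-4-O-(4-methoxybenzyl)-L-rhamnitol
Product: 11 6-deoxy-2,3-O-isopropylidene-4-O-(4-methoxybenzyl)-L-lyxo-hexos-5-ulose
Conditions: (COCl)2, DMSO, CH2Cl2, −78 °C; then iPr2NEt, −78 to −30 °C; used crude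
Reagents that add atoms: none
Why: In the Swern oxidation both hydroxyls are activated as alkoxysulfonium ions before base is added, so the 1,5-diol should give the keto aldehyde and not a lactone, while the hindered base at low temperature protects the α-alkoxy centres.

Step 7
Reactants: 11 6-deoxy-2,3-O-isopropylidene-4-O-(4-methoxybenzyl)-L-lyxo-hexos-5-ulose
Product: 12 (3R,4S,5S,6R)-3-hydroxy-4,5-O-isopropylidene-6-(4-methoxybenzyloxy)cyclohexan-1-one (O3 trans to O4)
Conditions: D-proline (30 mol %), DMSO, rt
Reagents that add atoms: none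
Why: D-proline condenses with the C5 ketone of 11, the iminium ion tautomerises to the less substituted enamine on the methyl side, this enamine adds to the C1 aldehyde and hydrolysis releases the β-hydroxy ketone 12, in which the former methyl carbon (ring C2) is bonded to the former aldehyde carbon (ring C3). The closest known reaction type is the amine-catalysed 6-enolexo aldolisation of keto aldehydes, the same bond construction as the ring-forming stage of the Ferrier carbocyclisation. The carbocycle closes in the 6-(enolexo)-exo-trig mode through a chair-like transition state. The new C3 stereocentre is controlled by the cis-fused dioxolane: in the chair that keeps O5 and the C6 ether equatorial, O4 is axial and the aldehyde C=O, hydrogen-bonded to the carboxylic acid of the catalyst, lies anti to the C4–O4 bond (Cornforth-type dipole minimisation), so O3 becomes axial and trans to O4, whereas the epimeric closure would force O3 and O5 into a syn-diaxial contact. D-Proline is chosen as the matched catalyst because its hydrogen-bonded (Houk–List type) transition state should deliver the tethered enamine to the Re face of the aldehyde, the face that this chair exposes. The step needs methyl-side regioselectivity and the absence of β-elimination or epimerisation, and both are secured by substrate and medium: an enamine toward C6 could only close a four-membered ring and suffers allylic strain, the α-branched aldehyde does not readily form an enamine, and the near-neutral conditions leave the dioxolane oxygens and the aldol hydroxyl in place.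

Step 8
Reactants: 12 aldol product; 13 tert-butyldimethylsilyl trifluoromethanesulfonate
Product: 14 3-O-tert-butyldimethylsilyl ether of 12
Conditions: TBSOTf, 2,6-lutidine, CH2Cl2, −78 °C
Reagents that add atoms: tert-butyldimethylsilyl trifluoromethanesulfonate, CC(C)(C)[Si](C)(C)OS(=O)(=O)C(F)(F)F
Why: Silylation with a silyl triflate and a hindered weak base is fast at −78 °C and should cap the β-hydroxyl before retro-aldol or dehydration can intervene.

Step 9
Reactants: 14 silyl ether; 15 N-(5-chloropyridin-2-yl)bis(trifluoromethanesulfonyl)imide (Comins reagent)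
Product: 16 C1 enol triflate (C1=C2) of 14, C3–C6 unchanged
Conditions: KN(SiMe3)2, THF, −78 °C; then 15, −78 °C
Reagents that add atoms: N-(5-chloropyridin-2-yl)bis(trifluoromethanesulfonyl)imide, O=S(=O)(N(c1ccc(Cl)cn1)S(=O)(=O)C(F)(F)F)C(F)(F)F
Why: Kinetic deprotonation of an α-alkoxy ketone by a bulky amide occurs at the unhindered C2 methylene and not at the oxygen-bearing C6 methine, and O-triflation of the enolate at −78 °C (enol triflate formation) should outrun E1cB loss of the C3 silyloxy group.

Step 10
Reactants: 16 enol triflate; 17 (tributylstannyl)methanol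
Product: 18 C7 allylic alcohol (1-hydroxymethyl-cyclohex-1-ene with O3 silyl, O4/O5 acetonide, O6 4-methoxybenzyl)
Conditions: Pd(PPh3)4 (cat.), LiCl, 1,4-dioxane, 100 °C
Reagents that add atoms: (tributylstannyl)methanol, CCCC[Sn](CCCC)(CCCC)CO
Why: Stille coupling (oxidative addition of zerovalent palladium into the C–OTf bond, chloride-assisted transfer of the hydroxymethyl group from tin, reductive elimination) forms C1–C7 with the double bond fixed at C1=C2.

Step 11
Reactants: 18 allylic alcohol; 19 benzoyl chloride
Product: 20 C7 benzoate of 18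
Conditions: BzCl, pyridine, DMAP (cat.), CH2Cl2, 0 °C
Reagents that add atoms: benzoyl chloride, O=C(Cl)c1ccccc1
Why: Acylation of the only free hydroxyl, a primary allylic alcohol, installs the first benzoate.

Step 12
Reactants: 20 fully protected C7 benzoate
Product: 21 (3R,4S,5R,6S)-1-(benzoyloxymethyl)cyclohex-1-ene-3,4,5,6-tetrol
Conditions: TFA, anisole, CH2Cl2, 0 °C; then H2O, rt
Reagents that add atoms: none
Why: Acidolysis should cleave the 4-methoxybenzyl ether (benzylic cation trapped by anisole), the silyl ether and the acetonide in one operation, while the benzoate and the electron-poor allylic system resist ionisation.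

Step 13
Reactants: 21 tetrol monobenzoate; 22 trimethyl orthobenzoate; 23 water
Product: 25 (3R,4S,5R,6S)-5-benzoyloxy-1-(benzoyloxymethyl)cyclohex-1-ene-3,4,6-triol (target), via cyclic orthobenzoate 24 (not isolated)
Conditions: PhC(OMe)3, CSA (cat.), MeCN, rt; then 80 % aq AcOH, rt
Reagents that add atoms: trimethyl orthobenzoate, COC(OC)(OC)c1ccccc1; water, O
Why: Orthoester exchange should close a five-membered ring only across the cis C4/C5 diol, and hydrolysis of the derived dioxolenium ion leaves the ester on the axial oxygen, which is O5 because allylic 1,2-strain with the C1 substituent holds O6 pseudoaxial and hence O5 axial.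

Compound list
1 | L-rhamnose | O=C[C@H](O)[C@H](O)[C@@H](O)[C@@H](O)C | starting material
2 | allyl alcohol | C=CCO | starting material
3 | allyl α-L-rhamnopyranoside | C=CCO[C@@H]1O[C@@H](C)[C@H](O)[C@@H](O)[C@H]1O | intermediate
4 | 2,2-dimethoxypropane | COC(C)(C)OC | starting material
5 | allyl 2,3-O-isopropylidene-α-L-rhamnopyranoside | C=CCO[C@@H]1O[C@@H](C)[C@H](O)[C@H]2OC(C)(C)O[C@@H]12 | intermediate
6 | 4-methoxybenzyl chloride | COc1ccc(CCl)cc1 | starting material
7 | allyl 2,3-O-isopropylidene-4-O-(4-methoxybenzyl)-α-L-rhamnopyranoside | C=CCO[C@@H]1O[C@@H](C)[C@H](OCc3ccc(OC)cc3)[C@H]2OC(C)(C)O[C@@H]12 | intermediate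
8 | (E)-prop-1-enyl 2,3-O-isopropylidene-4-O-(4-methoxybenzyl)-α-L-rhamnopyranoside | C/C=C/O[C@@H]1O[C@@H](C)[C@H](OCc3ccc(OC)cc3)[C@H]2OC(C)(C)O[C@@H]12 | intermediate
9 | 2,3-O-isopropylidene-4-O-(4-methoxybenzyl)-L-rhamnopyranose (anomeric mixture) | OC1O[C@@H](C)[C@H](OCc3ccc(OC)cc3)[C@H]2OC(C)(C)O[C@@H]12 | intermediate
10 | 2,3-O-isopropylidene-4-O-(4-methoxybenzyl)-L-rhamnitol | OC[C@H](O1)[C@H](OC1(C)C)[C@H]([C@@H](O)C)OCc1ccc(OC)cc1 | intermediate
11 | 6-deoxy-2,3-O-isopropylidene-4-O-(4-methoxybenzyl)-L-lyxo-hexos-5-ulose | O=C[C@H](O1)[C@H](OC1(C)C)[C@H](C(C)=O)OCc1ccc(OC)cc1 | intermediate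
12 | (3R,4S,5S,6R)-3-hydroxy-4,5-O-isopropylidene-6-(4-methoxybenzyloxy)cyclohexan-1-one | O=C1C[C@@H](O)[C@H](O2)[C@H](OC2(C)C)[C@H]1OCc1ccc(OC)cc1 | intermediate
13 | tert-butyldimethylsilyl trifluoromethanesulfonate | CC(C)(C)[Si](C)(C)OS(=O)(=O)C(F)(F)F | starting material
14 | 3-O-tert-butyldimethylsilyl ether of 12 | O=C1C[C@@H](O[Si](C)(C)C(C)(C)C)[C@H](O2)[C@H](OC2(C)C)[C@H]1OCc1ccc(OC)cc1 | intermediate
15 | N-(5-chloropyridin-2-yl)bis(trifluoromethanesulfonyl)imide | O=S(=O)(N(c1ccc(Cl)cn1)S(=O)(=O)C(F)(F)F)C(F)(F)F | starting material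
16 | C1 enol triflate of 14 (C1=C2) | O=S(=O)(OC1=C[C@@H](O[Si](C)(C)C(C)(C)C)[C@H](O2)[C@H](OC2(C)C)[C@H]1OCc1ccc(OC)cc1)C(F)(F)F | intermediate
17 | (tributylstannyl)methanol | CCCC[Sn](CCCC)(CCCC)CO | starting material
18 | 1-hydroxymethyl-cyclohex-1-ene with O3 silyl ether, O4/O5 acetonide, O6 4-methoxybenzyl ether | OCC1=C[C@@H](O[Si](C)(C)C(C)(C)C)[C@H](O2)[C@H](OC2(C)C)[C@H]1OCc1ccc(OC)cc1 | intermediate
19 | benzoyl chloride | O=C(Cl)c1ccccc1 | starting material
20 | C7 benzoate of 18 | O=C(OCC1=C[C@@H](O[Si](C)(C)C(C)(C)C)[C@H](O2)[C@H](OC2(C)C)[C@H]1OCc1ccc(OC)cc1)c1ccccc1 | intermediate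
21 | (3R,4S,5R,6S)-1-(benzoyloxymethyl)cyclohex-1-ene-3,4,5,6-tetrol | O=C(OCC1=C[C@@H](O)[C@H](O)[C@H](O)[C@H]1O)c1ccccc1 | intermediate
22 | trimethyl orthobenzoate | COC(OC)(OC)c1ccccc1 | starting material
23 | water | O | starting material
24 | 4,5-O-(α-methoxybenzylidene) orthoester of 21 | O=C(OCC1=C[C@@H](O)[C@H](O2)[C@H](OC2(OC)c2ccccc2)[C@H]1O)c1ccccc1 | intermediate
25 | (3R,4S,5R,6S)-5-benzoyloxy-1-(benzoyloxymethyl)cyclohex-1-ene-3,4,6-triol | O=C(OCC1=C[C@@H](O)[C@H](O)[C@H](OC(=O)c2ccccc2)[C@H]1O)c1ccccc1 | target

Total step count: 13. Longest linear sequence: 13 steps, from L-rhamnose.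

Steps most likely to fail

Step 7. The cyclisation may show poor facial selectivity at the aldehyde, or the aldol may lose water. The fallback sets out from 11 and makes the C3 configuration independent of the ring closure. Keto aldehyde 11 is cyclised with pyrrolidine and AcOH in CH2Cl2 without regard to selectivity, giving 12 together with its C3 epimer, the epimeric aldol F1. MsCl and Et3N at 0 °C convert both through the C3 mesylates F2 into one compound, the cyclohexenone F3. Conjugate borylation (B2pin2, CuCl, Xantphos, NaOtBu, MeOH, THF) should add boron to C3 anti to the C4–O bond on the convex face of the cis-fused bicycle, giving the β-boryl ketone F4. Oxidation with NaBO3·4H2O in THF/H2O proceeds with retention and returns to the route at 12.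

Step 9. Enolisation may lose regiocontrol toward C6, or the enolate may expel the C3 silyloxy group before it is trapped. The fallback sets out from 14 and avoids any enolate. Dimethylsulfonium methylide (trimethylsulfonium iodide, n-BuLi, THF, −10 °C; Corey–Chaykovsky reaction) adds the C7 carbon as the spiro-epoxide F5. Diethylaluminium 2,2,6,6-tetramethylpiperidide, Et2Al(TMP), in toluene at 0 °C then isomerises the epoxide to the allylic alcohol by syn removal of a proton from the accessible C2 methylene. This comes back to the route at 18.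

Step 13. The hemi-orthoester may open toward O4, or the orthoester may exchange with the allylic hydroxyls. The fallback sets out from 21 and uses a method of complementary regiochemistry. Bu2SnO in MeOH at reflux forms the 4,5-O-dibutylstannylene acetal F6 across the cis diol. BzCl in 1,4-dioxane at 0 °C acylates the equatorial oxygen of such acetals. If the orthoester route fails because the half-chair with O4 axial is populated, that same preference makes O5 the equatorial oxygen, and the fallback comes back to the route at 25.

Further compounds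
F1 | step 7 | C3 epimer of 12 (O3 cis to O4) | O=C1C[C@H](O)[C@H](O2)[C@H](OC2(C)C)[C@H]1OCc1ccc(OC)cc1
F2 | step 7 | 3-O-methanesulfonates of 12 and F1 (both C3 epimers) | O=C1CC(OS(C)(=O)=O)[C@H](O2)[C@H](OC2(C)C)[C@H]1OCc1ccc(OC)cc1
F3 | step 7 | 4,5-O-isopropylidene-6-(4-methoxybenzyloxy)cyclohex-2-en-1-one | O=C1C=C[C@H](O2)[C@H](OC2(C)C)[C@H]1OCc1ccc(OC)cc1
F4 | step 7 | 3-(pinacolatoboryl) ketone, boron trans to O4 | O=C1C[C@@H](B3OC(C)(C)C(C)(C)O3)[C@H](O2)[C@H](OC2(C)C)[C@H]1OCc1ccc(OC)cc1
F5 | step 9 | spiro-epoxide of 14 at C1 (C7 in the oxirane, epimers at C1) | C1OC12C[C@@H](O[Si](C)(C)C(C)(C)C)[C@H](O3)[C@H](OC3(C)C)[C@H]2OCc1ccc(OC)cc1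
F6 | step 13 | 4,5-O-dibutylstannylene acetal of 21 | O=C(OCC1=C[C@@H](O)[C@H](O2)[C@H](O[Sn]2(CCCC)CCCC)[C@H]1O)c1ccccc1
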